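## Structural features

The target is a furofuranone lignan: a tetrahydrofuran (C1, C2, O3, C4, C5) and a γ-butyrolactone (C1, C8, O7, C6, C5) fused cis through the C1–C5 bond, that is, a 3,7-dioxabicyclo[3.3.0]octan-8-one. C2 carries a 3,4-dihydroxyphenyl (catechol) ring and C6 a 3,4,5-trihydroxyphenyl (pyrogallol) ring; both aryl groups stand on the convex face, so H1/H5 are cis while H1/H2 and H5/H6 are trans. The four stereocentres C2, C1, C5 and C6 (2S, 1S, 5R, 6S) are contiguous along the chain C2–C1–C5–C6. The fragile parts are the five free phenols, which oxidise in air once deprotonated, and the two benzylic C–O bonds (C2–O3 and C6–O7). Each of these bonds is para to a phenolic oxygen, so it can ionise in strong acid, open to a quinone methide in base, or be cleaved by hydrogenolysis, and each of these events would scramble C2 or C6. The lactone is also sensitive to hydroxide and alkoxide, whereas C1 is safe because only the cis ring fusion is free of strain. The real difficulty is therefore to set C5 and C6 relative to C2 while the polyphenol stays masked by groups that come off without acid, base or hydrogen. The key step uses the C1–C5–C6 relationship: C1 is alpha to the C8 carbonyl and bonded to C5, and C6, the neighbour of C5, is benzylic and bears O7. This is the imprint of a C1 malonyl radical adding to a cinnamyl C5=C6 alkene, followed by oxidation at C6 and capture by a carboxyl oxygen.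

## Logic of the disconnections

17 ⇒ 16. The five phenolic O–H bonds are exchanged for O–Si bonds. The phenols are released last because every earlier intermediate is then non-acidic and not prone to oxidation. The forward step must remove five silyl groups without letting a phenoxide para to C2 or C6 persist.

16 ⇒ 14 (through 15). The C1–H bond is exchanged for a C1–C bond to a tert-butoxycarbonyl group. With this extra carboxyl C1 becomes a malonate carbon that can be oxidised to a radical, and C1 no longer needs to be set because the cis fusion fixes it on decarboxylation. The forward step must cleave the ester and lose CO2 without ionising C2–O3 or C6–O7.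

14 ⇒ 13. The C1–C5 and O7–C6 bonds are cut. Both rings and the stereocentres C1, C5 and C6 disappear, leaving an open-chain ether with one stereocentre (C2) and an E alkene. The forward step must close 5-exo, place the C5 side chain trans to the C2 aryl group, turn the C6 aryl group to the convex face, and lactonise faster than the C6 intermediate eliminates.

13 ⇒ 12. The bond from C1 to its second ester carbon is cut. The malonate is completed only at this point because a β-hydroxy or β-alkoxy malonate is an aldol or oxa-Michael adduct that can revert in base, which would cost the C2 configuration; an order that completes the malonate before the ether is made was rejected for that reason. What remains is a robust β-alkoxy ester. The forward acylation must be run cold and quenched with acid before the enolate expels the allylic alkoxide.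

12 ⇒ 5 + 11. The O3–C4 ether bond is cut on its allylic side, so the C2–O3 bond of the stereocentre is never broken. This is the convergent cut into two fragments of similar size, one aryl ring each. The forward step must form the ether without base and at the primary allylic terminus.

11 ⇒ 10. The imidate C–O bond is cut. The imidate is only the activated form of the allylic alcohol; it must be made and used without prolonged storage.

10 ⇒ 9. The two C4–H bonds are traded for the ester oxidation level. This brings the fragment back to an enoate that an olefination can make; the forward reduction must be 1,2-selective.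

9 ⇒ 7 + 8. The C5=C6 double bond is cut. This reduces the fragment to an aromatic aldehyde and a two-carbon phosphonate; the forward step must give the E alkene, although the geometry is lost again at the radical stage.

7 ⇒ 6. Three O–Si bonds are cut, leading back to a commercial aldehyde; the forward step must silylate three adjacent phenols completely.

5 ⇒ 4. The C2–H bond is cut (carbonyl reduction). The only stereocentre that has to be made by reagent control is thereby traced to a prochiral ketone flanked by an ester, an ideal substrate for chelation-controlled catalytic hydrogenation. The forward step must deliver the 3S alcohol with high enantioselectivity.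

4 ⇒ 2 + 3. The C1–C2 bond is cut (Claisen condensation). The ketone must come from the non-enolisable partner so that only one crossed product can form.

2 ⇒ 1. Two O–Si bonds are cut, leading back to a commercial ester; the forward step is a routine silylation.

## Other disconnections considered

Alternative 1: The cut is made at C5–C6 and C1–C2, which leaves C8, C1, C5 and C4 as a butenolide. In the forward direction the lithium salt of 2-[3,4,5-tris(TBSO)phenyl]-1,3-dithiane A2 would add to the β-carbon of the menthol-derived (5R)-5-menthyloxyfuran-2(5H)-one A1, anti to the menthyloxy group. The lactone enolate would then be trapped by 3,4-bis(TBSO)benzaldehyde A3 anti to the new substituent, giving the trans,trans lactone A4.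

- In favour: three components of similar size are joined in one flask, and the absolute configuration of C1 and C5 comes from an inexpensive auxiliary with a well-understood facial bias. On convergence, and on the reliability with which C1 and C5 are set, this plan is the better of the two. It is the equal of the chosen plan in needing no asymmetric catalyst after the auxiliary is in place.
- Against: the step closes neither ring of the target, and the lactone of A4 is the wrong one. Its ring oxygen sits on the acetal carbon C4, whereas the target needs O7 on C6 and O3 between C2 and C4. After the key step the dithiane would have to be unmasked next to two oxygen-rich arenes, the C6 ketone reduced with facial control, C4 brought down to the alcohol level, the lactone moved from C4 to C6, and the tetrahydrofuran closed onto C2. C2 (unassigned in A4) and C6 would both still be open, and these are the centres that define the difficulty. A 2-aryl-2-lithiodithiane is also a strong base toward aryl silyl ethers.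
- Comparison: structurally the alternative gives the full carbon skeleton and two of four stereocentres but no ring, whereas step 10 gives both rings and C1, C5 and C6 from a precursor in which C2 is already fixed. Mechanistically the polar conjugate addition and aldol sequence is at least as predictable as a radical cyclisation. In step count the three components are reached faster, but six or more operations would follow the coupling, so the total is expected to exceed twelve.

Alternative 2: The cut is made at O3–C2 and C1–C5. In the forward direction zerovalent palladium from Pd2(dba)3 and a chiral bisphosphine would open racemic 2-vinyloxirane A5 to an alkoxide-bearing π-allylpalladium. Its oxygen would add to C2 of dimethyl 2-[3,4-bis(TBSO)benzylidene]malonate A6, and the malonate anion would close on the allyl carbon next to the CH2O group, giving the 2,4-trans tetrahydrofuran A7.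

- In favour: the tetrahydrofuran, C2, C5 and the geminal diester on C1 arise in one catalytic enantioselective step from partners made in one or two steps. On absolute stereocontrol at the ring-forming step, and on the number of steps to the first cyclic intermediate, this plan is the better. It is the equal of the chosen plan in providing a diester on C1 so that one carbonyl is always cis to the C5 side chain.
- Against: A7 lacks the C6 aryl group and O7. The vinyl group would have to be cleaved to an aldehyde and an aryl–metal reagent added, creating C6 by open-chain carbonyl addition next to an epimerisable C5. Lactonisation and removal of a methyl ester would follow, and the usual nucleophilic dealkoxycarbonylation in a hot dipolar solvent is hard on aryl silyl ethers. The oxygen-rich arylidene malonate is a weak acceptor and oxa-Michael addition is reversible, so diastereo- and enantioselectivity for this substitution pattern are uncertain.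
- Comparison: structurally the alternative builds one ring and two stereocentres, against two rings and three stereocentres in step 10. Mechanistically it is ionic and catalytic in metal, which is arguably cleaner than a stoichiometric manganese oxidation, but it sets C6 without the cyclic control that the chosen plan has. In step count the two plans are about equal (ten to eleven steps against twelve).

Alternative 3: The cut is made at C1–C5 and O3–C4, through a cyclopropane in which C1 is bonded to both C5 and C4. In the forward direction Rh2(OAc)4 would convert the diazo keto ester A8 (the 2-diazo-3-aryl-3-oxopropanoate of an (S)-1-arylprop-2-en-1-ol) into a carbenoid that adds to the vinyl group, giving the cyclopropane-fused lactone A9. MgI2 in the same flask would open the C1–C4 bond by iodide attack at C4, and the ketone oxygen would close O3–C4 (Cloke–Wilson ring expansion), giving the dihydrofuran A10.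

- In favour: both rings form in one flask, C6 comes from a simple enantioenriched aryl vinyl carbinol and is relayed to C5 through the rigid bicyclo[3.1.0] lactone, and no malonate with a β-leaving group appears anywhere. On ring construction it is the equal of the chosen plan, and on the number of steps to the bicycle it is the better.
- Against: A10 is flat at C1 and C2, so the last two stereocentres would have to come from reduction of a tetrasubstituted push–pull enol ether. Hydrogen delivered to the convex face would place H1 and H2 cis, that is, the C2 aryl group on the concave face, whereas the target has H1 and H2 trans. Correcting this would need epimerisation at C2 through the benzylic cation or quinone methide, the very process the chosen plan avoids. Hydrogenation also threatens both benzylic C–O bonds. The ester of A8 is a benzylic and allylic ester of an oxygen-rich arene that can ionise or transpose under MgI2, and a diazo compound has to be handled.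
- Comparison: structurally the alternative reaches the bicycle faster but leaves two stereocentres open, one of them mismatched with the intrinsic facial bias. The chosen plan fixes C2 first and uses it to control the rest. Mechanistically both plans form C1–C5 by a reactive C1 intermediate adding to an alkene. In step count the alternative is shorter up to A10 but not reliably shorter to the target.

Key step: step 10

Remarks on the chemistry: TBS stands for tert-butyldimethylsilyl and TBSO for the corresponding silyloxy group. The ether carbon keeps one spatial arrangement from 5 to 17; it is labelled R in 14 and 15 only because C1 there outranks the aryl ring.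

Assumption: RuCl2[(R)-BINAP] is taken to reduce the aryl β-keto ester 4 with the same facial sense as alkyl β-keto esters, which corresponds to 3S in 5.

## Route

Step 1
Reactants: 1 methyl 3,4-dihydroxybenzoate
Product: 2 methyl 3,4-bis(TBSO)benzoate
Conditions: TBSCl (2.5 equiv), imidazole (5 equiv), DMF, rt
Reagents that add atoms: tert-butyldimethylsilyl chloride, CC(C)(C)[Si](C)(C)Cl
Why: Silylation of both phenols through the N-silylimidazolium species; the methyl ester is inert, and masking the catechol here removes acidic and oxidisable hydroxyl groups before any enolate chemistry.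

Step 2
Reactants: 2 methyl 3,4-bis(TBSO)benzoate; 3 tert-butyl acetate
Product: 4 tert-butyl 3-[3,4-bis(TBSO)phenyl]-3-oxopropanoate
Conditions: 3 (3 equiv), LiN(iPr)2 (3 equiv), THF, −78 °C; add 2, −78 → −30 °C; AcOH
Reagents that add atoms: none
Why: Crossed Claisen condensation: the lithium enolate of 3 acylates on the non-enolisable aryl ester, and the β-keto ester is held as its enolate until the quench, which prevents a second addition. The bulky tert-butyl ester suppresses self-condensation, and the low temperature should keep the liberated methoxide from attacking the aryl silyl ethers.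

Step 3
Reactants: 4 tert-butyl 3-[3,4-bis(TBSO)phenyl]-3-oxopropanoate
Product: 5 tert-butyl (3S)-3-[3,4-bis(TBSO)phenyl]-3-hydroxypropanoate
Conditions: RuCl2[(R)-BINAP] (1 mol%), H2 (50 atm), EtOH, 50 °C
Reagents that add atoms: none
Why: Noyori asymmetric hydrogenation: the β-keto ester chelates divalent ruthenium and the (R)-BINAP pocket exposes one carbonyl face to hydride transfer, which should set the carbinol centre as 3S (the facial sense that gives (R)-3-hydroxybutanoates; the descriptor differs because aryl outranks CH2CO2tBu). Aryl silyl ethers, the arene rings and the tert-butyl ester are not reduced under these conditions.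

Step 4
Reactants: 6 3,4,5-trihydroxybenzaldehyde
Product: 7 3,4,5-tris(TBSO)benzaldehyde
Conditions: TBSCl (3.6 equiv), imidazole (7 equiv), DMF, rt
Reagents that add atoms: tert-butyldimethylsilyl chloride, CC(C)(C)[Si](C)(C)Cl
Why: Exhaustive silylation of the three adjacent phenols under the same mild conditions as step 1; the aldehyde is untouched and the air-sensitive pyrogallol is masked at once.

Step 5
Reactants: 7 3,4,5-tris(TBSO)benzaldehyde; 8 triethyl phosphonoacetate
Product: 9 ethyl (2E)-3-[3,4,5-tris(TBSO)phenyl]prop-2-enoate
Conditions: 8 (1.2 equiv), NaH (1.15 equiv), THF, 0 °C; add 7, 0 °C → rt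
Reagents that add atoms: none
Why: Horner–Wadsworth–Emmons olefination: the stabilised phosphonate anion adds reversibly and the anti oxaphosphetane collapses to the E enoate. The anion is preformed with a slight deficit of NaH so that no free hydride or alkoxide meets the silyl ethers.

Step 6
Reactants: 9 ethyl (2E)-3-[3,4,5-tris(TBSO)phenyl]prop-2-enoate
Product: 10 (2E)-3-[3,4,5-tris(TBSO)phenyl]prop-2-en-1-ol
Conditions: iBu2AlH (2.3 equiv), CH2Cl2, −78 °C; aq. potassium sodium tartrate
Reagents that add atoms: none
Why: 1,2-Reduction of the enoate by the Lewis-acidic aluminium hydride gives the allylic alcohol without touching the alkene or the silyl ethers; the E geometry is retained.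

Step 7
Reactants: 10 (2E)-3-[3,4,5-tris(TBSO)phenyl]prop-2-en-1-ol
Product: 11 (2E)-3-[3,4,5-tris(TBSO)phenyl]prop-2-en-1-yl 2,2,2-trichloroacetimidate
Conditions: Cl3CCN (1.5 equiv), DBU (10 mol%), CH2Cl2, 0 °C; rapid filtration through Et3N-deactivated silica
Reagents that add atoms: trichloroacetonitrile, N#CC(Cl)(Cl)Cl
Why: Base-catalysed addition of the allylic alkoxide to the nitrile gives the imidate. Catalytic DBU at 0 °C does not cleave aryl silyl ethers, and the product is used at once so that thermal rearrangement to the allylic trichloroacetamide has no time to occur.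

Step 8
Reactants: 5 tert-butyl (3S)-3-[3,4-bis(TBSO)phenyl]-3-hydroxypropanoate; 11 (2E)-3-[3,4,5-tris(TBSO)phenyl]prop-2-en-1-yl 2,2,2-trichloroacetimidate
Product: 12 tert-butyl (3S)-3-[3,4-bis(TBSO)phenyl]-3-{[(2E)-3-[3,4,5-tris(TBSO)phenyl]prop-2-en-1-yl]oxy}propanoate
Conditions: 11 (1.6 equiv), Me3SiOTf (5 mol%), CH2Cl2, −40 → 0 °C; Et3N
Reagents that add atoms: none
Why: Acid-catalysed trichloroacetimidate etherification: the protonated imidate ionises to an aryl-stabilised allyl cation that the secondary alcohol attacks at the unhindered CH2 terminus, keeping the conjugated E alkene. The stereocentre is untouched because its C–O bond is never broken, and the absence of base excludes retro-aldol cleavage or dehydration of the β-hydroxy ester.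

Step 9
Reactants: 12 tert-butyl (3S)-3-[3,4-bis(TBSO)phenyl]-3-{[(2E)-3-[3,4,5-tris(TBSO)phenyl]prop-2-en-1-yl]oxy}propanoate
Product: 13 di-tert-butyl 2-[(S)-[3,4-bis(TBSO)phenyl]{[(2E)-3-[3,4,5-tris(TBSO)phenyl]prop-2-en-1-yl]oxy}methyl]propanedioate
Conditions: LiN(iPr)2 (2.1 equiv), THF, −78 °C, 20 min; Boc2O (1.2 equiv), −78 °C; AcOH, −78 °C
Reagents that add atoms: di-tert-butyl dicarbonate, CC(C)(C)OC(=O)OC(=O)OC(C)(C)C
Why: Claisen-type C-acylation of the lithium ester enolate by the dicarbonate; the second equivalent of base stores the product as its malonate enolate. Chelation of lithium by the ether oxygen holds the C–O bond out of alignment with the enolate π system, and the cold acidic quench protonates the malonate before cinnamyl oxide can be expelled, so the C2 configuration should be carried over unchanged.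

Step 10
Reactants: 13 di-tert-butyl 2-[(S)-[3,4-bis(TBSO)phenyl]{[(2E)-3-[3,4,5-tris(TBSO)phenyl]prop-2-en-1-yl]oxy}methyl]propanedioate
Product: 14 tert-butyl (1R,2R,5R,6S)-2-[3,4-bis(TBSO)phenyl]-8-oxo-6-[3,4,5-tris(TBSO)phenyl]-3,7-dioxabicyclo[3.3.0]octane-1-carboxylate
Conditions: Mn(OAc)3·2H2O (2.2 equiv), Cu(OAc)2·H2O (0.2 equiv), degassed AcOH (0.05 M), 60 °C, argon
Reagents that add atoms: none
Why: Trivalent manganese forms the manganese enolate of the malonate and, by inner-sphere electron transfer, the electrophilic C1 malonyl radical, which adds to the nearer alkene carbon C5 in a 5-exo-trig closure that makes the tetrahydrofuran and leaves a benzylic radical at C6. Divalent copper, returned to that state by trivalent manganese, oxidises this radical to the benzylic cation, which is captured by the carbonyl oxygen of the tert-butyl ester held cis to it on C1; this is a five-membered closure onto a cationic carbon, and the dialkoxycarbenium ion then loses isobutene to give the lactone. The closest known reaction type is the Mn(OAc)3/Cu(OAc)2 oxidative free-radical cyclisation of unsaturated malonates that ends in lactonisation. C5 is controlled by the existing C2 centre: in the chair-like transition state of the 5-exo closure the C2 aryl group lies pseudoequatorial, which puts the new side chain on C5 trans to it. C6 is controlled by the shape of the forming bicycle, the cation closing with its aryl group turned to the convex face and away from C4. C1 becomes stereogenic only through the lactonisation and follows from C5, because only the ester cis to C6 can reach the cation. The step needs 5-exo rather than 6-endo closure, secured by the C2–O3–C4 tether and by the benzylic stabilisation of the C6 radical, and it needs lactonisation to outrun loss of the C5 hydrogen or capture by acetate, secured by the geminal diester and the oxygen-rich aryl ring. The acidic medium keeps the malonate from expelling cinnamyl alcohol, and the quaternary C1 of 14 has no hydrogen left for further oxidation.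

Step 11
Reactants: 14 tert-butyl (1R,2R,5R,6S)-2-[3,4-bis(TBSO)phenyl]-8-oxo-6-[3,4,5-tris(TBSO)phenyl]-3,7-dioxabicyclo[3.3.0]octane-1-carboxylate
Product: 16 (1S,2S,5R,6S)-2-[3,4-bis(TBSO)phenyl]-6-[3,4,5-tris(TBSO)phenyl]-3,7-dioxabicyclo[3.3.0]octan-8-one, via carboxylic acid 15 (not isolated)
Conditions: CF3CO2H/CH2Cl2 (1:4), 0 °C; evaporate; PhMe, 100 °C
Reagents that add atoms: none
Why: Acidolysis of the tert-butyl ester by alkyl–oxygen cleavage gives the malonic-type acid 15, which loses CO2 on heating through the cyclic six-centre transition state; the lactone enol then takes up its proton on the convex face, the only way to the strain-free cis fusion, so C1 is set as 1S. Aryl silyl ethers tolerate brief cold CF3CO2H, ionisation at C2 is disfavoured by the two carbonyl groups on C1, and the twisted para silyloxy group gives little help to ionisation at C6.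

Step 12
Reactants: 16 (1S,2S,5R,6S)-2-[3,4-bis(TBSO)phenyl]-6-[3,4,5-tris(TBSO)phenyl]-3,7-dioxabicyclo[3.3.0]octan-8-one
Product: 17 (1S,2S,5R,6S)-2-(3,4-dihydroxyphenyl)-6-(3,4,5-trihydroxyphenyl)-3,7-dioxabicyclo[3.3.0]octan-8-one
Conditions: Bu4NF (6 equiv), AcOH (9 equiv), THF, 0 °C, argon; pH 5 work-up
Reagents that add atoms: none
Why: Fluoride cleaves the five aryl O–Si bonds, driven by the strength of the Si–F bond. Acetic acid protonates each phenoxide as it forms, which should prevent expulsion of O7 or O3 through a quinone methide (epimerisation at C6 or C2), opening of the lactone, and air oxidation of the catechol and pyrogallol rings.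

## Compound list

1 | methyl 3,4-dihydroxybenzoate | COC(=O)c1ccc(O)c(O)c1 | starting material
2 | methyl 3,4-bis(TBSO)benzoate | COC(=O)c1ccc(O[Si](C)(C)C(C)(C)C)c(O[Si](C)(C)C(C)(C)C)c1 | intermediate
3 | tert-butyl acetate | CC(=O)OC(C)(C)C | starting material
4 | tert-butyl 3-[3,4-bis(TBSO)phenyl]-3-oxopropanoate | CC(C)(C)OC(=O)CC(=O)c1ccc(O[Si](C)(C)C(C)(C)C)c(O[Si](C)(C)C(C)(C)C)c1 | intermediate
5 | tert-butyl (3S)-3-[3,4-bis(TBSO)phenyl]-3-hydroxypropanoate | CC(C)(C)OC(=O)C[C@H](O)c1ccc(O[Si](C)(C)C(C)(C)C)c(O[Si](C)(C)C(C)(C)C)c1 | intermediate
6 | 3,4,5-trihydroxybenzaldehyde | O=Cc1cc(O)c(O)c(O)c1 | starting material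
7 | 3,4,5-tris(TBSO)benzaldehyde | O=Cc1cc(O[Si](C)(C)C(C)(C)C)c(O[Si](C)(C)C(C)(C)C)c(O[Si](C)(C)C(C)(C)C)c1 | intermediate
8 | triethyl phosphonoacetate | CCOC(=O)CP(=O)(OCC)OCC | starting material
9 | ethyl (2E)-3-[3,4,5-tris(TBSO)phenyl]prop-2-enoate | CCOC(=O)/C=C/c1cc(O[Si](C)(C)C(C)(C)C)c(O[Si](C)(C)C(C)(C)C)c(O[Si](C)(C)C(C)(C)C)c1 | intermediate
10 | (2E)-3-[3,4,5-tris(TBSO)phenyl]prop-2-en-1-ol | OC/C=C/c1cc(O[Si](C)(C)C(C)(C)C)c(O[Si](C)(C)C(C)(C)C)c(O[Si](C)(C)C(C)(C)C)c1 | intermediate
11 | (2E)-3-[3,4,5-tris(TBSO)phenyl]prop-2-en-1-yl 2,2,2-trichloroacetimidate | N=C(OC/C=C/c1cc(O[Si](C)(C)C(C)(C)C)c(O[Si](C)(C)C(C)(C)C)c(O[Si](C)(C)C(C)(C)C)c1)C(Cl)(Cl)Cl | intermediate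
12 | tert-butyl (3S)-3-[3,4-bis(TBSO)phenyl]-3-{[(2E)-3-[3,4,5-tris(TBSO)phenyl]prop-2-en-1-yl]oxy}propanoate | C(/C=C/c1cc(O[Si](C)(C)C(C)(C)C)c(O[Si](C)(C)C(C)(C)C)c(O[Si](C)(C)C(C)(C)C)c1)O[C@H](c1ccc(O[Si](C)(C)C(C)(C)C)c(O[Si](C)(C)C(C)(C)C)c1)CC(=O)OC(C)(C)C | intermediate
13 | di-tert-butyl 2-[(S)-[3,4-bis(TBSO)phenyl]{[(2E)-3-[3,4,5-tris(TBSO)phenyl]prop-2-en-1-yl]oxy}methyl]propanedioate | C(/C=C/c1cc(O[Si](C)(C)C(C)(C)C)c(O[Si](C)(C)C(C)(C)C)c(O[Si](C)(C)C(C)(C)C)c1)O[C@H](c1ccc(O[Si](C)(C)C(C)(C)C)c(O[Si](C)(C)C(C)(C)C)c1)C(C(=O)OC(C)(C)C)C(=O)OC(C)(C)C | intermediate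
14 | tert-butyl (1R,2R,5R,6S)-2-[3,4-bis(TBSO)phenyl]-8-oxo-6-[3,4,5-tris(TBSO)phenyl]-3,7-dioxabicyclo[3.3.0]octane-1-carboxylate (cis-fused, both aryl groups on the convex face) | O=C1O[C@H](c2cc(O[Si](C)(C)C(C)(C)C)c(O[Si](C)(C)C(C)(C)C)c(O[Si](C)(C)C(C)(C)C)c2)[C@H]2CO[C@H](c3ccc(O[Si](C)(C)C(C)(C)C)c(O[Si](C)(C)C(C)(C)C)c3)[C@@]12C(=O)OC(C)(C)C | intermediate
15 | (1S,2R,5R,6S)-2-[3,4-bis(TBSO)phenyl]-8-oxo-6-[3,4,5-tris(TBSO)phenyl]-3,7-dioxabicyclo[3.3.0]octane-1-carboxylic acid | O=C1O[C@H](c2cc(O[Si](C)(C)C(C)(C)C)c(O[Si](C)(C)C(C)(C)C)c(O[Si](C)(C)C(C)(C)C)c2)[C@H]2CO[C@H](c3ccc(O[Si](C)(C)C(C)(C)C)c(O[Si](C)(C)C(C)(C)C)c3)[C@@]12C(=O)O | intermediate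
16 | (1S,2S,5R,6S)-2-[3,4-bis(TBSO)phenyl]-6-[3,4,5-tris(TBSO)phenyl]-3,7-dioxabicyclo[3.3.0]octan-8-one | O=C1O[C@H](c2cc(O[Si](C)(C)C(C)(C)C)c(O[Si](C)(C)C(C)(C)C)c(O[Si](C)(C)C(C)(C)C)c2)[C@H]2CO[C@H](c3ccc(O[Si](C)(C)C(C)(C)C)c(O[Si](C)(C)C(C)(C)C)c3)[C@@H]12 | intermediate
17 | (1S,2S,5R,6S)-2-(3,4-dihydroxyphenyl)-6-(3,4,5-trihydroxyphenyl)-3,7-dioxabicyclo[3.3.0]octan-8-one | O=C1O[C@H](c2cc(O)c(O)c(O)c2)[C@H]2CO[C@H](c3ccc(O)c(O)c3)[C@@H]12 | target

## Step count and least certain steps

Total step count: 12. Longest linear sequence: 9 steps (steps 4 to 12, from 6 to 17); the other branch (steps 1 to 3) joins at step 8.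

**Step 10 (key step).** Three processes could go wrong.

- Facial selectivity at C5 may erode, because the two ester groups on the radical carbon crowd the C2 substituents and weaken the preference for the pseudoequatorial aryl group.
- Cinnamyl alcohol may be lost by retro-oxa-Michael cleavage of the manganese enolate before the radical forms, since enolisation of a hindered substituted malonate is slow.
- The oxidised C6 centre may be diverted by loss of the C5 hydrogen, by capture by acetate, or by loss of the para silyl group through a quinone-methide-like cation, if lactonisation is not fast enough.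

The fallback sets out from 12 and returns at 14. The lithium enolate of 13 generated as in step 9 would be brominated in the flask with N-bromosuccinimide at −78 °C instead of being protonated. This would give the bromomalonate di-tert-butyl 2-bromo-2-[(R)-[3,4-bis(TBSO)phenyl]{[(2E)-3-[3,4,5-tris(TBSO)phenyl]prop-2-en-1-yl]oxy}methyl]propanedioate F1 (same spatial arrangement at the ether carbon as 13), which has no acidic hydrogen and so cannot expel cinnamyl alcohol. Irradiation with blue light in MeCN at room temperature with fac-Ir(ppy)3 (1 mol%) and 2,6-lutidine should give the same malonyl radical by single-electron reduction of the C–Br bond. After the 5-exo closure the benzylic radical would be oxidised by the tetravalent iridium form of the catalyst and the cation captured by the tert-butyl ester as in step 10, giving 14. This is a visible-light atom-transfer cyclisation with radical–polar crossover, a known reaction type for bromomalonates and styrenes, and it avoids hot acid and a stoichiometric metal oxidant.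

**Step 9.** The ester enolate of 12 may undergo β-elimination of cinnamyl oxide, because the product would be a cinnamate conjugated with an oxygen-rich arene. Acylation may also stall through proton transfer from the newly formed malonate to unreacted enolate. The fallback sets out from 5 and returns at 13. Compound 5 would be converted with LiN(iPr)2 (3 equiv) into its dianion, whose alkoxide cannot leave, and acylated at carbon with Boc2O at −78 °C to give di-tert-butyl 2-[(S)-[3,4-bis(TBSO)phenyl](hydroxy)methyl]propanedioate F2. Etherification of F2 with 11 under Me3SiOTf catalysis, as in step 8, would then give 13 directly.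

**Step 8.** The imidate may rearrange to the allylic trichloroacetamide or give the branched ether, because its allyl cation forms very easily. The benzylic alcohol of 5 may also ionise under the acid catalyst, which would erode the stereocentre. The fallback sets out from 5 and 7 and returns at 12. Compound 5 would be allylated with allyl 2,2,2-trichloroacetimidate and catalytic CF3SO3H to give tert-butyl (3S)-3-(allyloxy)-3-[3,4-bis(TBSO)phenyl]propanoate F3. Compound 7 would be methylenated with methyltriphenylphosphonium bromide and KOtBu to give 3,4,5-tris(TBSO)styrene F4. Cross-metathesis of F3 with an excess of F4, using the second-generation Grubbs catalyst RuCl2(H2IMes)(PCy3)(=CHPh) in CH2Cl2 at 40 °C, should then give the E alkene 12.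

**Step 11.** The C6–O7 bond (and less probably the C2–O3 bond) may ionise in CF3CO2H, leading to epimerisation or to Friedel–Crafts attack of the cation on the other arene. Decarboxylation of the quaternary acid may also be slow enough to demand a higher temperature. The fallback sets out from 14 and returns at 15. Me3SiOTf with 2,6-lutidine in CH2Cl2 at 0 °C would exchange the tert-butyl group for silicon under buffered aprotic conditions, giving the silyl ester trimethylsilyl (1R,2R,5R,6S)-2-[3,4-bis(TBSO)phenyl]-8-oxo-6-[3,4,5-tris(TBSO)phenyl]-3,7-dioxabicyclo[3.3.0]octane-1-carboxylate F5. Work-up with pH 5 buffer would hydrolyse F5 to 15, which would be decarboxylated by heating as in step 11.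

**Step 3.** Enantioselectivity may be incomplete and the reduction slow, because the ketone is deactivated by the para silyloxy group. Solvolytic loss of silyl groups may also occur in warm alcohol if traces of HCl accompany the catalyst. The fallback sets out from 4 and returns at 5. NaBH4 in THF/MeOH at 0 °C would give the racemic alcohol tert-butyl 3-[3,4-bis(TBSO)phenyl]-3-hydroxypropanoate F6. Kinetic resolution with Burkholderia cepacia lipase and vinyl acetate in tBuOMe at 30 °C is expected, from the usual size-based preference of this lipase for secondary alcohols, to acetylate the R enantiomer. This would give the acetate tert-butyl (3R)-3-acetoxy-3-[3,4-bis(TBSO)phenyl]propanoate F7 and leave (3S)-alcohol 5, which would be separated by chromatography.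

## Further compounds

F1 | step 10 | di-tert-butyl 2-bromo-2-[(R)-[3,4-bis(TBSO)phenyl]{[(2E)-3-[3,4,5-tris(TBSO)phenyl]prop-2-en-1-yl]oxy}methyl]propanedioate | C(/C=C/c1cc(O[Si](C)(C)C(C)(C)C)c(O[Si](C)(C)C(C)(C)C)c(O[Si](C)(C)C(C)(C)C)c1)O[C@H](c1ccc(O[Si](C)(C)C(C)(C)C)c(O[Si](C)(C)C(C)(C)C)c1)C(Br)(C(=O)OC(C)(C)C)C(=O)OC(C)(C)C
F2 | step 9 | di-tert-butyl 2-[(S)-[3,4-bis(TBSO)phenyl](hydroxy)methyl]propanedioate | O[C@H](c1ccc(O[Si](C)(C)C(C)(C)C)c(O[Si](C)(C)C(C)(C)C)c1)C(C(=O)OC(C)(C)C)C(=O)OC(C)(C)C
F3 | step 8 | tert-butyl (3S)-3-(allyloxy)-3-[3,4-bis(TBSO)phenyl]propanoate | C=CCO[C@H](c1ccc(O[Si](C)(C)C(C)(C)C)c(O[Si](C)(C)C(C)(C)C)c1)CC(=O)OC(C)(C)C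
F4 | step 8 | 3,4,5-tris(TBSO)styrene | C=Cc1cc(O[Si](C)(C)C(C)(C)C)c(O[Si](C)(C)C(C)(C)C)c(O[Si](C)(C)C(C)(C)C)c1
F5 | step 11 | trimethylsilyl (1R,2R,5R,6S)-2-[3,4-bis(TBSO)phenyl]-8-oxo-6-[3,4,5-tris(TBSO)phenyl]-3,7-dioxabicyclo[3.3.0]octane-1-carboxylate | O=C1O[C@H](c2cc(O[Si](C)(C)C(C)(C)C)c(O[Si](C)(C)C(C)(C)C)c(O[Si](C)(C)C(C)(C)C)c2)[C@H]2CO[C@H](c3ccc(O[Si](C)(C)C(C)(C)C)c(O[Si](C)(C)C(C)(C)C)c3)[C@@]12C(=O)O[Si](C)(C)C
F6 | step 3 | racemic tert-butyl 3-[3,4-bis(TBSO)phenyl]-3-hydroxypropanoate | CC(C)(C)OC(=O)CC(O)c1ccc(O[Si](C)(C)C(C)(C)C)c(O[Si](C)(C)C(C)(C)C)c1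
F7 | step 3 | tert-butyl (3R)-3-acetoxy-3-[3,4-bis(TBSO)phenyl]propanoate | CC(C)(C)OC(=O)C[C@@H](OC(C)=O)c1ccc(O[Si](C)(C)C(C)(C)C)c(O[Si](C)(C)C(C)(C)C)c1
A1 | alternative 1 | (5R)-5-[(1R,2S,5R)-menthyloxy]furan-2(5H)-one | O=C1C=C[C@H](O[C@@H]2C[C@H](C)CC[C@H]2C(C)C)O1
A2 | alternative 1 | 2-[3,4,5-tris(TBSO)phenyl]-1,3-dithiane | C1CSC(SC1)c1cc(O[Si](C)(C)C(C)(C)C)c(O[Si](C)(C)C(C)(C)C)c(O[Si](C)(C)C(C)(C)C)c1
A3 | alternative 1 | 3,4-bis(TBSO)benzaldehyde | O=Cc1ccc(O[Si](C)(C)C(C)(C)C)c(O[Si](C)(C)C(C)(C)C)c1
A4 | alternative 1 | 3,4-trans-4,5-trans 3-{[3,4-bis(TBSO)phenyl](hydroxy)methyl}-4-{2-[3,4,5-tris(TBSO)phenyl]-1,3-dithian-2-yl}-5-menthyloxydihydrofuran-2(3H)-one (carbinol centre unassigned) | O=C1O[C@@H](O[C@@H]4C[C@H](C)CC[C@H]4C(C)C)[C@H](C5(c2cc(O[Si](C)(C)C(C)(C)C)c(O[Si](C)(C)C(C)(C)C)c(O[Si](C)(C)C(C)(C)C)c2)SCCCS5)[C@H]1C(O)c3ccc(O[Si](C)(C)C(C)(C)C)c(O[Si](C)(C)C(C)(C)C)c3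
A5 | alternative 2 | racemic 2-vinyloxirane | C=CC1CO1
A6 | alternative 2 | dimethyl 2-[3,4-bis(TBSO)benzylidene]malonate | COC(=O)C(=Cc1ccc(O[Si](C)(C)C(C)(C)C)c(O[Si](C)(C)C(C)(C)C)c1)C(=O)OC
A7 | alternative 2 | dimethyl (2R,4R)-2-[3,4-bis(TBSO)phenyl]-4-vinyltetrahydrofuran-3,3-dicarboxylate (2,4-trans) | C=C[C@H]1CO[C@H](c3ccc(O[Si](C)(C)C(C)(C)C)c(O[Si](C)(C)C(C)(C)C)c3)C1(C(=O)OC)C(=O)OC
A8 | alternative 3 | (1S)-1-[3,4,5-tris(TBSO)phenyl]prop-2-en-1-yl 2-diazo-3-[3,4-bis(TBSO)phenyl]-3-oxopropanoate | [N-]=[N+]=C(C(=O)c1ccc(O[Si](C)(C)C(C)(C)C)c(O[Si](C)(C)C(C)(C)C)c1)C(=O)O[C@H](c1cc(O[Si](C)(C)C(C)(C)C)c(O[Si](C)(C)C(C)(C)C)c(O[Si](C)(C)C(C)(C)C)c1)C=C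
A9 | alternative 3 | 1-[3,4-bis(TBSO)benzoyl]-4-[3,4,5-tris(TBSO)phenyl]-3-oxabicyclo[3.1.0]hexan-2-one (aryl group on the face opposite to the cyclopropane, configuration as in the SMILES) | O=C1O[C@H](c2cc(O[Si](C)(C)C(C)(C)C)c(O[Si](C)(C)C(C)(C)C)c(O[Si](C)(C)C(C)(C)C)c2)[C@H]2C[C@@]12C(=O)c1ccc(O[Si](C)(C)C(C)(C)C)c(O[Si](C)(C)C(C)(C)C)c1
A10 | alternative 3 | (5R,6S)-2-[3,4-bis(TBSO)phenyl]-6-[3,4,5-tris(TBSO)phenyl]-3,7-dioxabicyclo[3.3.0]oct-1-en-8-one | O=C1O[C@H](c2cc(O[Si](C)(C)C(C)(C)C)c(O[Si](C)(C)C(C)(C)C)c(O[Si](C)(C)C(C)(C)C)c2)[C@H]2COC(c3ccc(O[Si](C)(C)C(C)(C)C)c(O[Si](C)(C)C(C)(C)C)c3)=C12
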